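**Assumptions (one line):** tartrate and SEGPHOS enantiomers are chosen to give the drawn configurations (the two Ir couplings use opposite ligand enantiomers because the C7/C8 and C10/C11 units are mirror-related). Racemic vinyl epoxides 13 and 19 converge through a common π-allyl-Ir (dynamic kinetic asymmetric transformation). Numbering follows the target SMILES (C1 = CH3 of the propenyl, C15 = CH3 of the ethyl ketone).

## Retrosynthesis
1. Myriaporone 4 ⇐ acid removal of the acetonide and dioxolane ketal ⇐ C9 ketone 22 ⇐ cleavage of the exocyclic C9=CH2 of 20 (hydroxyl-directed OsO4, then NaIO4).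
2. 20 ⇐ Ir-catalysed transfer-hydrogenative coupling (C7–C8 bond, anti-diol) of cis-epoxy alcohol 9 with the 2-substituted vinyl epoxide 19 (proposed new).
3. 19 ⇐ α-methylenation and Corey–Chaykovsky epoxidation of an aldehyde obtained from anti-diol 14, which comes from the same Ir coupling (C10–C11 bond) of ketal-alcohol 12 with butadiene monoxide 13.
4. 9 ⇐ Sharpless AE of a Z-allylic alcohol made from (R)-Roche ester by Z-Wittig and Still–Gennari olefination.
5. Rings are formed in this order: epoxide (step 8), dioxolane ketal (step 9), dioxane acetonide (step 12). There are no carbocycles.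

## Route

**Step 1**
Reactants: 1 methyl (R)-3-hydroxy-2-methylpropanoate
Product: 2 methyl (R)-3-(TBSO)-2-methylpropanoate
Conditions: TBSCl, imidazole, DMF, 0 °C → rt
Reagents that add atoms: TBSCl, C[Si](C)(Cl)C(C)(C)C
Why: Standard silylation of the primary alcohol; the stereocentre is untouched.

**Step 2**
Reactants: 2
Product: 3 (R)-3-(TBSO)-2-methylpropanal
Conditions: DIBAL-H, CH2Cl2, –78 °C
Reagents that add atoms: none
Why: Partial ester reduction; the aluminium hemiacetal collapses only on work-up, so there is no over-reduction.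

**Step 3**
Reactants: 3
Product: 4 (Z)-alkene TBS ether
Conditions: EtPPh3Br, NaHMDS, THF, –78 °C → rt
Reagents that add atoms: ethyltriphenylphosphonium bromide, CC[P+](c1ccccc1)(c1ccccc1)c1ccccc1.[Br-]
Why: A non-stabilised ylide reacts through a cis-oxaphosphetane (Wittig reaction), giving the Z-propenyl unit.

**Step 4**
Reactants: 4
Product: 5 (2S,3Z)-2-methylpent-3-en-1-ol
Conditions: TBAF, THF, 0 °C
Reagents that add atoms: none
Why: Fluoride desilylation.

**Step 5**
Reactants: 5
Product: 6 (2S,3Z)-2-methylpent-3-enal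
Conditions: DMP, NaHCO3, CH2Cl2, 0 °C; use the crude aldehyde immediately
Reagents that add atoms: none
Why: Neutral Dess–Martin oxidation minimises epimerisation of the labile α-stereocentre.

**Step 6**
Reactants: 6
Product: 7 methyl (2Z,4S,5Z)-2,4-dimethylhepta-2,5-dienoate
Conditions: (CF3CH2O)2P(O)CH(CH3)CO2Me, KHMDS, 18-crown-6, THF, –78 °C (aldehyde added last)
Reagents that add atoms: methyl 2-[bis(2,2,2-trifluoroethoxy)phosphoryl]propanoate, COC(=O)C(C)P(=O)(OCC(F)(F)F)OCC(F)(F)F
Why: Still–Gennari olefination is kinetically Z-selective, which places C4 cis to the ester carbon (C7).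

**Step 7**
Reactants: 7
Product: 8 (2Z,4S,5Z)-2,4-dimethylhepta-2,5-dien-1-ol
Conditions: DIBAL-H (2.5 equiv), CH2Cl2, –78 °C
Reagents that add atoms: none
Why: Ester-to-alcohol reduction without alkene isomerisation.

**Step 8**
Reactants: 8
Product: 9 (2R,3S,4S,5Z)-2,3-epoxy-2,4-dimethylhept-5-en-1-ol
Conditions: Ti(OiPr)4, D-(–)-DET, TBHP, 4 Å MS, CH2Cl2, –20 °C
Reagents that add atoms: tert-butyl hydroperoxide, CC(C)(C)OO
Why: Sharpless asymmetric epoxidation, in which the Ti-tartrate catalyst fixes the face of O-transfer and so sets C5/C6; the Z-alkene gives the epoxide with C4 and C7 cis, as in the target.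

**Step 9**
Reactants: 10 pent-1-en-3-one (ethyl vinyl ketone)
Product: 11 2-ethyl-2-vinyl-1,3-dioxolane
Conditions: TMSOCH2CH2OTMS, TMSOTf (cat.), CH2Cl2, –78 → 0 °C
Reagents that add atoms: 1,2-bis(trimethylsilyloxy)ethane, C[Si](C)(C)OCCO[Si](C)(C)C
Why: Noyori ketalisation masks C13 as a ketal that survives the later Ir, ylide and Grignard-free conditions.

**Step 10**
Reactants: 11
Product: 12 2-(2-ethyl-1,3-dioxolan-2-yl)ethan-1-ol
Conditions: 9-BBN, THF, 0 °C → rt; then NaOH, H2O2
Reagents that add atoms: hydrogen peroxide, OO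
Why: Anti-Markovnikov hydroboration–oxidation of the terminal vinyl group.

**Step 11**
Reactants: 12; 13 2-vinyloxirane (3,4-epoxy-1-butene)
Product: 14 (2S,3S)-1-(2-ethyl-1,3-dioxolan-2-yl)-3-(hydroxymethyl)pent-4-en-2-ol
Conditions: [Ir(cod)Cl]2 (2.5 mol %), (R)-SEGPHOS (5 mol %), 3-nitrobenzoic acid (10 mol %), Cs2CO3 (10 mol %), THF, 100 °C
Reagents that add atoms: none
Why: Proposed new method: Ir(I) ionises the vinyl epoxide to a π-allyl-Ir bearing a pendant alkoxide, alcohol 12 is dehydrogenated to the aldehyde, and addition through the (E)-σ-allyl chair gives the anti 2-vinyl-1,3-diol with ligand-controlled C10/C11 configuration. The closest known reactions are Krische Ir-catalysed crotylation from α-methylallyl acetate and Tsuji–Trost opening of vinyl epoxides.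

**Step 12**
Reactants: 14
Product: 15 (4S,5S)-4-[(2-ethyl-1,3-dioxolan-2-yl)methyl]-2,2-dimethyl-5-vinyl-1,3-dioxane
Conditions: Me2C(OMe)2, PPTS (cat.), CH2Cl2, rt
Reagents that add atoms: 2,2-dimethoxypropane, COC(C)(C)OC
Why: Acetonide protection of the 1,3-diol (a mild transketalisation that leaves the ketal intact).

**Step 13**
Reactants: 15
Product: 16 2-[(4S,5S)-4-[(2-ethyl-1,3-dioxolan-2-yl)methyl]-2,2-dimethyl-1,3-dioxan-5-yl]ethan-1-ol
Conditions: 9-BBN, THF, rt; then NaOH, H2O2, 0 °C
Reagents that add atoms: hydrogen peroxide, OO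
Why: Hydroboration is selective for the terminal vinyl group and proceeds with retention at C10.

**Step 14**
Reactants: 16
Product: 17 2-[(4S,5S)-4-[(2-ethyl-1,3-dioxolan-2-yl)methyl]-2,2-dimethyl-1,3-dioxan-5-yl]acetaldehyde
Conditions: DMP, NaHCO3, CH2Cl2, rt
Reagents that add atoms: none
Why: Oxidation of the primary alcohol; C10 is β to the aldehyde and cannot epimerise.

**Step 15**
Reactants: 17
Product: 18 2-[(4S,5S)-…-1,3-dioxan-5-yl]prop-2-enal (α-methylene aldehyde)
Conditions: HCHO (37 % aq.), pyrrolidine (10 mol %), propionic acid (10 mol %), THF, rt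
Reagents that add atoms: formaldehyde, C=O
Why: Organocatalytic Mannich/elimination α-methylenation (Erkkilä–Pihko type) installs the exocyclic =CH2 that becomes the C9 carbonyl carbon's partner.

**Step 16**
Reactants: 18
Product: 19 2-{1-[(4S,5S)-…-1,3-dioxan-5-yl]ethenyl}oxirane (epimeric at the oxirane carbon)
Conditions: Me3S+ I–, n-BuLi, THF, –10 °C
Reagents that add atoms: trimethylsulfonium iodide, C[S+](C)C.[I-]
Why: Corey–Chaykovsky 1,2-addition of the sulfonium ylide to the enal gives the 2-substituted vinyl epoxide. The epoxide epimers are harmless because the stereocentre is destroyed on π-allyl formation in step 17.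

**Step 17**
Reactants: 9; 19
Product: 20 acetonide/ketal-protected anti-diol with exocyclic methylene (target numbering: 4S,5S,6R,7S,8R,10S,11S)
Conditions: [Ir(cod)Cl]2 (2.5 mol %), (S)-SEGPHOS (5 mol %), 3-nitrobenzoic acid (10 mol %), Cs2CO3 (10 mol %), THF, 90 °C
Reagents that add atoms: none
Why: Proposed new method: the same Ir-π-allyl/alkoxide mechanism as step 11, now between a neopentylic epoxy alcohol and a 2-substituted, stereochemically complex vinyl epoxide. The allyl terminus carrying CH2O– adds to the transiently formed epoxy aldehyde through the (E)-σ-allyl chair, setting the anti C7/C8 pair (reagent-controlled) and leaving the C9=CH2 alkene; this is the convergent C–C bond. The closest known reactions are Krische Ir-catalysed anti-crotylation and vinyl-epoxide Tsuji–Trost allylation.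

**Step 18**
Reactants: 20
Product: 21 tetrol (C9 tertiary alcohol; C9 epimeric mixture)
Conditions: OsO4 (1.2 equiv), TMEDA, CH2Cl2, –78 °C; then aq. NaHSO3, THF, rt
Reagents that add atoms: osmium tetroxide, O=[Os](=O)(=O)=O
Why: Donohoe hydroxyl-directed dihydroxylation favours the exocyclic alkene, which sits next to the free C7-OH/C8-CH2OH, over the Z-alkene; the new C9 stereocentre is irrelevant because it is cleaved in step 19.

**Step 19**
Reactants: 21
Product: 22 ketone (C9 carbonyl)
Conditions: NaIO4, NaHCO3, THF–H2O (3:1), 0 °C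
Reagents that add atoms: none
Why: Malaprade cleavage of the vicinal C9(OH)–CH2OH diol gives the ketone and formaldehyde; the C8 centre is not touched.

**Step 20**
Reactants: 22
Product: 23 myriaporone 4
Conditions: CSA (0.3 equiv), MeOH–H2O (4:1), 35 °C
Reagents that add atoms: water, O
Why: Acid hydrolysis of the acetonide and the dioxolane ketal releases the free diol and the C13 ketone, giving the target.

## Compound list
1 | methyl (R)-3-hydroxy-2-methylpropanoate | COC(=O)[C@H](C)CO | starting material
2 | methyl (R)-3-(TBSO)-2-methylpropanoate | COC(=O)[C@H](C)CO[Si](C)(C)C(C)(C)C | intermediate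
3 | (R)-3-(TBSO)-2-methylpropanal | O=C[C@H](C)CO[Si](C)(C)C(C)(C)C | intermediate
4 | tert-butyl(dimethyl){[(2S,3Z)-2-methylpent-3-en-1-yl]oxy}silane | C/C=C\[C@H](C)CO[Si](C)(C)C(C)(C)C | intermediate
5 | (2S,3Z)-2-methylpent-3-en-1-ol | C/C=C\[C@H](C)CO | intermediate
6 | (2S,3Z)-2-methylpent-3-enal | C/C=C\[C@H](C)C=O | intermediate
7 | methyl (2Z,4S,5Z)-2,4-dimethylhepta-2,5-dienoate | C/C=C\[C@H](C)/C=C(/C)C(=O)OC | intermediate
8 | (2Z,4S,5Z)-2,4-dimethylhepta-2,5-dien-1-ol | C/C=C\[C@H](C)/C=C(/C)CO | intermediate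
9 | (2R,3S,4S,5Z)-2,3-epoxy-2,4-dimethylhept-5-en-1-ol | C/C=C\[C@H](C)[C@@H]1O[C@]1(C)CO | intermediate
10 | pent-1-en-3-one | C=CC(=O)CC | starting material
11 | 2-ethyl-2-vinyl-1,3-dioxolane | C=CC1(CC)OCCO1 | intermediate
12 | 2-(2-ethyl-1,3-dioxolan-2-yl)ethan-1-ol | OCCC1(CC)OCCO1 | intermediate
13 | 2-vinyloxirane | C=CC1CO1 | starting material
14 | (2S,3S)-1-(2-ethyl-1,3-dioxolan-2-yl)-3-(hydroxymethyl)pent-4-en-2-ol | C=C[C@@H](CO)[C@@H](O)CC1(CC)OCCO1 | intermediate
15 | (4S,5S)-4-[(2-ethyl-1,3-dioxolan-2-yl)methyl]-2,2-dimethyl-5-vinyl-1,3-dioxane | C=C[C@H]1COC(C)(C)O[C@H]1CC2(CC)OCCO2 | intermediate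
16 | 2-[(4S,5S)-4-[(2-ethyl-1,3-dioxolan-2-yl)methyl]-2,2-dimethyl-1,3-dioxan-5-yl]ethan-1-ol | OCC[C@H]1COC(C)(C)O[C@H]1CC2(CC)OCCO2 | intermediate
17 | corresponding acetaldehyde | O=CC[C@H]1COC(C)(C)O[C@H]1CC2(CC)OCCO2 | intermediate
18 | corresponding 2-substituted prop-2-enal | C=C(C=O)[C@H]1COC(C)(C)O[C@H]1CC2(CC)OCCO2 | intermediate
19 | corresponding 2-vinyl-type oxirane (oxirane carbon epimeric) | C=C(C1CO1)[C@H]2COC(C)(C)O[C@H]2CC3(CC)OCCO3 | intermediate
20 | coupling product (4S,5S,6R,7S,8R,10S,11S; cis-epoxide, Z-alkene, exocyclic methylene) | C/C=C\[C@H](C)[C@@H]1O[C@]1(C)[C@@H](O)[C@@H](CO)C(=C)[C@H]2COC(C)(C)O[C@H]2CC3(CC)OCCO3 | intermediate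
21 | C9-diol (tetrol; C9 mixture) | C/C=C\[C@H](C)[C@@H]1O[C@]1(C)[C@@H](O)[C@@H](CO)C(O)(CO)[C@H]2COC(C)(C)O[C@H]2CC3(CC)OCCO3 | intermediate
22 | protected C9 ketone | C/C=C\[C@H](C)[C@@H]1O[C@]1(C)[C@@H](O)[C@@H](CO)C(=O)[C@H]2COC(C)(C)O[C@H]2CC3(CC)OCCO3 | intermediate
23 | myriaporone 4 | C/C=C\[C@H](C)[C@@H]1O[C@]1(C)[C@@H](O)[C@@H](CO)C(=O)[C@@H](CO)[C@@H](O)CC(=O)CC | target

**Total steps:** 20. **Longest linear sequence:** 12 (steps 1–8, 17–20; the other branch, steps 9–16, gives the same 12), which is 60 % of the total.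

## Three steps most likely to fail
1. **Step 17 (and its model, step 11), the proposed new Ir coupling.** The hindered neopentylic epoxy alcohol, base and heat may cause low conversion, Payne-type or alkene-isomerisation side reactions, or mismatched diastereoselectivity. Fallback (known chemistry): oxidise 9 to the aldehyde and build C7–C8 by a Paterson E-boron-enolate anti-aldol with a ketone made from 15 (Wacker oxidation, then aqueous HCHO hydroxymethylation); make 14 by Roush tartrate-modified (E)-γ-(silyloxymethyl)allylboration of the aldehyde from 12.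
2. **Step 18, chemoselective dihydroxylation of the exocyclic alkene in the presence of the Z-alkene.** Fallback: carry the Z-propenyl as a propynyl group (Ohira–Bestmann homologation then MeI on the C3 aldehyde), cleave the exocyclic alkene by plain ozonolysis, and finish with a Lindlar reduction.
3. **Step 20, global acid deprotection in the presence of the epoxide and β-hydroxy ketones (the dioxolane ketal is the hard part).** Fallback: replace the ketal by a C13 silyl ether (from pentane-1,3-diol), remove the acetonide under mild PPTS/MeOH, and oxidise C13 with DMP as the penultimate step.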